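## The problem

Compound 21, (2S,3R,6S,8S,9R)-2-bromo-8-chloro-1,1,9-trimethyl-5-methylidenespiro[5.5]undecane-3,9-diol, is a spiro[5.5]undecane. Its locants (ring A = C1–C6, ring B = C6–C11) are used in the discussion, while the names of intermediates 9–20 number ring A in the opposite sense (their C1–C5 are C5–C1 of 21) and ring B in the same sense. The spiro carbon C6 is bonded in ring A to the gem-dimethyl carbon C1 and to the methylidene-bearing C5, so both ring A bonds at C6 join fully substituted carbons and are out of reach of ordinary enolate alkylation. The five stereocentres form two sets: the cis bromohydrin C2/C3 in ring A, and the secondary chloride C8 with the tertiary carbinol C9 (hydroxyl cis to chlorine) in ring B; C6 is stereogenic only because chlorine sits on C8 and not on C10. Inside each ring control is available. C1, the bulkier ring A neighbour of C6, takes the equatorial site on ring B, which makes the C8 chloride (equatorial, cis to C1) the stable epimer of an α-chloro ketone and sends a methyl nucleophile to C9 from the equatorial side. The axial methyl on C1 shields one face of C3, so hydride gives the alcohol cis to an equatorial C2 bromine. Between the rings there is almost no communication, because ring A senses the difference between the two arms of ring B only through a distant equatorial chlorine; the two sets therefore need separate absolute control. The cis halohydrins cannot close to epoxides but can undergo semipinacol ring contraction with base, silver salts or strong Lewis acids; together with the neopentyl secondary bromide, the tertiary alcohol and an exocyclic alkene that moves into the ring under acid, this calls for late, near-neutral introduction of these groups. The enabling feature is that ring B is a cyclohexane oxygenated at C9, para to C6 (a reduced 4-alkylphenol), and that C5 is an sp2 carbon two atoms from the oxygenated C3. An aryl ynone C3(=O)–C4≡C5 can therefore let the phenol para carbon attack C5, which closes ring A, forms the C5–C6 bond and leaves a dienone with two enantiotopic arms.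

## Retrosynthesis

The methylidene group of 21 is traced to the primary allylic alcohol of triol 18. In the forward sense the C–O bond of the hydroxymethyl group is exchanged for a diazene that loses nitrogen, forming C4–H and the exocyclic double bond together. Carbonyl olefination at C5 would have to occur next to C6 and β to the C3 oxygen, and a methylidene group carried from the start would expose C4 to enolisation in every base step. Keeping the alkene endocyclic (C4=C5) and conjugated to a C3 ketone protects C4 and leaves that ketone only one enolisable side. The forward step only has to engage the primary alcohol before the hindered secondary and tertiary ones. 18 arises from 17 by removal of both silyl groups.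

The bromohydrin is cut at C3–H and C2–Br: 17 from bromo enone 16 by reduction, and 16 from enone 14 by bromination of its α′-enol silane 15. The cis relation is local (hydride equatorial, bromine equatorial), but ring B cannot decide which cis pair forms relative to C6. A chiral transfer-hydrogenation catalyst acting on a ketone that epimerises at C2 solves both tasks at once. Epoxide or diol routes would give the trans halohydrin, and electrophilic bromination of the enolate is the only practical way to put bromine on the neopentyl carbon. The forward step must epimerise C2 faster than it reduces the slower epimer.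

Cutting the C9–CH3 bond of 14 leads to α-chloro ketone 13; cutting C8–Cl and C7–H of 13 leads to enone 11, whose C7=C8 bond marks the arm that will carry chlorine. A cis chlorohydrin cannot come from an alkene or an epoxide, so carbonyl addition to an α-chloro ketone is the logical construction. Conjugate hydride addition to 11 gives the enol silane 12 on the correct side only, which no direct enolisation could guarantee. The forward steps must chlorinate 12 directly, because its simple hydrolysis would erase the stereochemical information at C6, and must add methyl to the ring B ketone faster than to the hindered ring A enone.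

Enone 11 results from adding two hydrogens (C11–H, C10–H) to one of the two enantiotopic C=C bonds of trienedione 9, through dienol silane 10. This is the point where C6 becomes stereogenic, and it does so on a flat cross-conjugated dienone, the substrate class for which enantiotopic-group-selective copper hydride reduction is established; a later, saturated ketone would require a much harder enantioselective enolisation. 9 is achiral and contains every carbon of 21 except the C9 methyl group. The catalyst must tell C1 from C5 as neighbours of C6 and must spare the trisubstituted ring A enone.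

Cutting the C5–C6 bond of 9 opens ring A and rearomatises ring B, giving phenol ynone 8. Of the two crowded bonds at C6 this is the one that a π-acid-catalysed ipso attack can form, and forming it also turns the arene into the dienone needed for the desymmetrisation. Cutting C1–C6 instead would ask a tertiary cation to meet a tetrasubstituted enol (Alternative 3). 8 is acyclic in its tether, achiral and free of stereocentres. The forward reaction must be ipso- and 6-endo-selective.

Ynone 8 is cut at the C3–C4 acyl–alkynyl bond into Weinreb amide 5 and lithium acetylide 7, made from silyl ether 6, whose CH2O carbon becomes the methylidene carbon. 5 comes from acid 4 and this from methyl ether 3, which is cut at the C1–C6 aryl–CMe2 bond into anisole 1 and 3-methylbut-2-enoic acid 2. A Friedel–Crafts alkylation forms that bond while the ring is still a simple arene; the methyl ether directs it para and is removed before the alkyne is present.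

## Roads not taken

Alternative 1: The cut is the C3–C4 bond of ring A, made last. Me2AlCl would promote an intramolecular carbonyl-ene reaction of the α-bromo aldehyde A2: the isopropenyl group on the future spiro carbon adds through its CH2 terminus to the aldehyde and gives a methyl hydrogen to oxygen. The product A1 is the 9-O-triethylsilyl ether of 21, with methylidene group and C3 carbinol in place.
- Merits: ring A is finished in one step, the exocyclic alkene forms directly in its final position, no allylic transposition or ketone reduction is needed, and ring B enters with C8 and C9 complete.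
- Weak points: A2 holds two adjacent fully substituted carbons (C1, C6) in an open chain, with C6 already a stereocentre relative to C8/C9, and the ene step does nothing to build them. The α-bromo aldehyde can epimerise or lose HBr under the Lewis acid. The cis C2/C3 relation depends on a chair-like transition state that places the complexed oxygen axial beside an axial methyl group. A stepwise cationic course would give chloride capture or an endocyclic alkene.
- Comparison: at the end this road is better than the chosen one, which needs four steps (9 to 12) to finish ring A. The chosen plan sets against this that both crowded bonds at C6 come from one Friedel–Crafts step and one catalytic cyclisation of an achiral precursor, a problem A2 leaves unsolved.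

Alternative 2: The cut removes C8 from ring B: the chloro dienone A3 is traced to the five-membered silyloxy diene A4 of a spiro[4.5]decane. Dichlorocarbene (from CHCl3 and KOC(CH3)3, or from Cl3CCO2Na) adds to the enol silane double bond, and the dichlorocyclopropane opens with loss of chloride and silicon, so the inserted carbon arrives carrying chlorine.
- Merits: chlorine is on the correct arm by construction, the two arms of A3 differ electronically (a 2-chloro enone beside a plain enone), and C6 is already defined. No enantiotopic-group selection is needed; in this respect the road is stronger than the chosen one, whose step 6 rests on ligand control alone.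
- Weak points: the quaternary stereocentre of A4 must first be made enantioselectively. The carbene must spare the electron-rich vinylogous ester alkene of ring A and the second diene double bond. Basic carbene generation meets an enolisable ring. After expansion both ring B alkenes must still be reduced, C8 set by protonation and C9 by methyl addition, and a ring A carbonyl next to the spiro carbon turned into the methylidene group by a hindered olefination.
- Comparison: the chosen plan pays for its unbiased dienone with one ligand-controlled step, but reaches the whole carbon skeleton less one methyl in five steps and stores the methylidene carbon in a form that needs no carbonyl olefination.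

Alternative 3: The cut is the C1–C6 bond. BF3·OEt2 ionises the tertiary trifluoroacetate of A6 with participation of the neighbouring bromine, and the tetrasubstituted enol silane exocyclic to ring B attacks the CMe2 carbon. This closes ring A to the α-quaternary ketone A5, which carries the C2 bromide and the C3 silyl ether and has ring B as an ethylene ketal.
- Merits: the ring A stereocentres arrive with an acyclic fragment, where they can be set with absolute control, and bromine participation should preserve C2. Here this road is better than the chosen plan, which obtains C2/C3 only late by a dynamic kinetic reduction.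
- Weak points: the new bond joins a tertiary cation to a tetrasubstituted carbon, so elimination to an isopropenyl group, attack at the bromine-bearing carbon and return of trifluoroacetate compete. Ring B of A5 is still symmetric, so chlorine must later go to one of two diastereotopic arms that ring A distinguishes only from afar, the same inter-ring problem in reverse and now on a saturated ketone. The C5 ketone, flanked by the spiro carbon and β to a silyloxy group, must be methylenated.
- Comparison: the chosen plan sets against the early ring A control a catalytic, redox-neutral ring closure that delivers the dienone required for an established desymmetrisation, and it avoids both a cationic union of two fully substituted carbons and a hindered olefination.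

Key step: step 5

Assumption: silyl ether 6 is a catalogue reagent (otherwise one silylation from prop-2-yn-1-ol), and the senses of induction in steps 6 and 10 are those of the accepted models for these catalysts; should either prove opposite, the antipodal ligand is used and nothing else changes.

Step 1
Reactants: 1 anisole; 2 3-methylbut-2-enoic acid
Product: 3 3-(4-methoxyphenyl)-3-methylbutanoic acid
Conditions: AlCl3 (2.5 equiv), anisole (3 equiv), CH2Cl2, 0 → 23 °C; aq HCl work-up
Reagents that add atoms: none
Why: Friedel–Crafts alkylation (hydroarylation of the unsaturated acid): the AlCl3-complexed acid gives a tertiary β-cation that anisole traps para, the ortho positions being too crowded for a tertiary electrophile; this makes the aryl–CMe2 bond (future C1–C6) and no stereocentre.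

Step 2
Reactants: 3 3-(4-methoxyphenyl)-3-methylbutanoic acid
Product: 4 3-(4-hydroxyphenyl)-3-methylbutanoic acid
Conditions: BBr3 (3 equiv), CH2Cl2, −78 → 23 °C; H2O
Reagents that add atoms: none
Why: Aryl methyl ether cleavage with BBr3; it is done here because neither the Weinreb amide nor the ynone would tolerate it later, and the acyloxyborane of the acid is hydrolysed on work-up.

Step 3
Reactants: 4 3-(4-hydroxyphenyl)-3-methylbutanoic acid
Product: 5 3-(4-hydroxyphenyl)-N-methoxy-N,3-dimethylbutanamide
Conditions: MeNHOMe·HCl, EDC·HCl, HOBt (cat.), N-methylmorpholine, CH2Cl2, 0 → 23 °C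
Reagents that add atoms: N,O-dimethylhydroxylamine hydrochloride, CNOC.Cl
Why: Carbodiimide amide coupling to the Weinreb amide; the amine is far more nucleophilic than the phenol, and any aryl ester formed is aminolysed under the same conditions.

Step 4
Reactants: 5 3-(4-hydroxyphenyl)-N-methoxy-N,3-dimethylbutanamide; 6 tert-butyl(dimethyl)(prop-2-yn-1-yloxy)silane
Product: 8 1-{[tert-butyl(dimethyl)silyl]oxy}-6-(4-hydroxyphenyl)-6-methylhept-2-yn-4-one, via lithium silyloxypropynide 7 (not isolated)
Conditions: 6 (2.6 equiv), n-BuLi (2.5 equiv), THF, −78 °C; then 5, −78 → 0 °C; poured into cold aq NH4Cl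
Reagents that add atoms: none
Why: Weinreb ketone synthesis: one equivalent of 7 deprotonates the phenol and a second adds to the amide to give a chelated tetrahedral adduct that releases the ynone only on quench, so no second addition occurs; the cold acidic quench keeps the liberated amine from adding to the ynone.

Step 5
Reactants: 8 1-{[tert-butyl(dimethyl)silyl]oxy}-6-(4-hydroxyphenyl)-6-methylhept-2-yn-4-one
Product: 9 1-({[tert-butyl(dimethyl)silyl]oxy}methyl)-5,5-dimethylspiro[5.5]undeca-1,7,10-triene-3,9-dione
Conditions: Ph3PAuNTf2 (5 mol %), CH2Cl2 (0.02 M), 23 °C
Reagents that add atoms: none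
Why: Monovalent gold binds the alkyne of 8; conjugation with the carbonyl group makes the alkyne carbon bearing the CH2OSi group (future C5) the electrophilic one, and the phenol carbon para to OH, which already carries the tether, attacks it anti to gold. Loss of the phenolic proton from the resulting oxocarbenium ion gives the cross-conjugated dienone, and protodeauration of the α-aurated enone installs the vinylic hydrogen and returns the catalyst. The closest known reaction type is the gold- or silver-catalysed dearomative ipso-cyclisation of phenol- and anisole-tethered ynones to spirocyclic dienones; 8 is the homologue with one more tether atom. Ring A closes in the 6-endo-dig mode, and the bond from the spiro carbon to its sp2 neighbour forms beside a quaternary carbon without enolate chemistry. No stereocentre arises: 9 is achiral and its two dienone arms are enantiotopic. The step needs ipso over ortho attack, secured because OH activates only the para carbon and an ortho closure would need a seven-membered ring, and β over α attack (6-endo over 5-exo), secured by the polarity of the ynone. The gem-dimethyl group favours the folded conformer, and high dilution suppresses intermolecular addition of the phenol O–H to the activated alkyne.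

Step 6
Reactants: 9 1-({[tert-butyl(dimethyl)silyl]oxy}methyl)-5,5-dimethylspiro[5.5]undeca-1,7,10-triene-3,9-dione
Product: 11 (6R)-1-({[tert-butyl(dimethyl)silyl]oxy}methyl)-5,5-dimethylspiro[5.5]undeca-1,7-diene-3,9-dione, via diethoxymethylsilyl dienol ether 10 (not isolated)
Conditions: Cu(OAc)2·H2O (5 mol %), (R)-DTBM-SEGPHOS (5.5 mol %), (EtO)2MeSiH (1.2 equiv), toluene, −20 °C; then 1 M HCl, THF, 0 °C, 10 min
Reagents that add atoms: diethoxy(methyl)silane, CCO[SiH](C)OCC (silicon only in 10; 11 keeps hydrogen alone)
Why: Ligand-controlled copper hydride 1,4-hydrosilylation of one of the two enantiotopic C=C bonds of a 4,4-disubstituted cyclohexa-2,5-dienone (catalytic desymmetrisation); the chiral bisphosphine–CuH complex selects the arm and so fixes C6, the only stereocentre of 11. The product is held as dienol silane 10, which cannot be reduced again, the β,β-disubstituted ring A enone reacts far more slowly, and mild acid protonates C10 to give the conjugated enone.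

Step 7
Reactants: 11 (6R)-1-({[tert-butyl(dimethyl)silyl]oxy}methyl)-5,5-dimethylspiro[5.5]undeca-1,7-diene-3,9-dione
Product: 13 (6R,8S)-1-({[tert-butyl(dimethyl)silyl]oxy}methyl)-8-chloro-5,5-dimethylspiro[5.5]undec-1-ene-3,9-dione, via dimethylphenylsilyl enol ether 12 (not isolated)
Conditions: [(Ph3P)CuH]6 (5 mol %), PhMe2SiH (1.3 equiv), toluene, 23 °C; then THF, N-chlorosuccinimide (1.2 equiv), −78 → 0 °C; then LiCl, DMF, 23 °C
Reagents that add atoms: N-chlorosuccinimide, ClN1C(=O)CCC1=O; dimethyl(phenyl)silane, C[SiH](C)c1ccccc1 (silicon only in 12)
Why: Copper hydride 1,4-hydrosilylation of the remaining enone gives the enol silane on the C8 side only, and electrophilic chlorination of a silyl enol ether by N-chlorosuccinimide then puts chlorine on C8. C8 is an epimerisable α-chloro ketone centre: chloride exchange in DMF should equilibrate it to the epimer with chlorine equatorial and cis to the equatorial CMe2 carbon, since the other epimer has chlorine syn-axial to the axial ring A carbon on C6.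

Step 8
Reactants: 13 (6R,8S)-1-({[tert-butyl(dimethyl)silyl]oxy}methyl)-8-chloro-5,5-dimethylspiro[5.5]undec-1-ene-3,9-dione
Product: 14 (6R,8S,9R)-1-({[tert-butyl(dimethyl)silyl]oxy}methyl)-8-chloro-9-hydroxy-5,5,9-trimethylspiro[5.5]undec-1-en-3-one
Conditions: MeMgBr (1.15 equiv), toluene/THF, −78 °C; aq NH4Cl at −78 °C
Reagents that add atoms: methylmagnesium bromide, C[Mg]Br
Why: Grignard 1,2-addition to an α-chloro ketone, the classical entry to cis chlorohydrins; the saturated, chlorine-activated ring B ketone should react before the conjugated ring A ketone, one face of which is blocked by an axial methyl group. In the locked chair (CMe2 carbon and chlorine equatorial) methyl should enter from the equatorial side, away from the axial hydrogens on C7 and C11, which makes the C9 hydroxyl axial and cis to chlorine; the cold quench prevents semipinacol rearrangement of the magnesium alkoxide.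

Step 9
Reactants: 14 (6R,8S,9R)-1-({[tert-butyl(dimethyl)silyl]oxy}methyl)-8-chloro-9-hydroxy-5,5,9-trimethylspiro[5.5]undec-1-en-3-one
Product: 16 (6S,8S,9R)-4-bromo-1-({[tert-butyl(dimethyl)silyl]oxy}methyl)-8-chloro-5,5,9-trimethyl-9-[(trimethylsilyl)oxy]spiro[5.5]undec-1-en-3-one (both C4 epimers), via bis-trimethylsilyl dienol ether 15 (not isolated)
Conditions: LiN(iPr)2 (2.3 equiv), THF, −78 °C; Me3SiCl (2.6 equiv), −78 → 0 °C; then N-bromosuccinimide (1.05 equiv), THF, −78 → 0 °C
Reagents that add atoms: chlorotrimethylsilane, C[Si](C)(C)Cl; N-bromosuccinimide, BrN1C(=O)CCC1=O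
Why: Kinetic α′-deprotonation of the enone (the C4 methylene between carbonyl and CMe2, as in other 5,5-dimethylcyclohexenones) with silyl trapping gives the cross-conjugated silyloxydiene 15, and bromination of a silyl enol ether by N-bromosuccinimide puts bromine on C4 only; the tertiary alkoxide is silylated in the same operation, which protects the chlorohydrin. The configuration at C4 is left open because it is labile and is settled in step 10.

Step 10
Reactants: 16 (6S,8S,9R)-4-bromo-1-({[tert-butyl(dimethyl)silyl]oxy}methyl)-8-chloro-5,5,9-trimethyl-9-[(trimethylsilyl)oxy]spiro[5.5]undec-1-en-3-one (both C4 epimers)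
Product: 17 (3R,4S,6S,8S,9R)-4-bromo-1-({[tert-butyl(dimethyl)silyl]oxy}methyl)-8-chloro-5,5,9-trimethyl-9-[(trimethylsilyl)oxy]spiro[5.5]undec-1-en-3-ol
Conditions: RuCl[(S,S)-TsDPEN](p-cymene) (5 mol %), HCO2H/Et3N (1:1), CH2Cl2, 25 °C
Reagents that add atoms: none
Why: Noyori–Ikariya asymmetric transfer hydrogenation with dynamic kinetic resolution of a cyclic α-halo ketone to a cis halohydrin: the amine base epimerises C4 through the dienol, and the catalyst, reading the C1=C2 double bond as the π-substituent, should deliver hydride to the face of C3 that gives the 3R alcohol. Hydride can reach C3 only from the equatorial side, opposite the axial methyl on C5, and the epimer with equatorial bromine is the one reduced, so hydroxyl and bromine end up cis (4S); both centres are thus fixed by the catalyst and not by ring B.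

Step 11
Reactants: 17 (3R,4S,6S,8S,9R)-4-bromo-1-({[tert-butyl(dimethyl)silyl]oxy}methyl)-8-chloro-5,5,9-trimethyl-9-[(trimethylsilyl)oxy]spiro[5.5]undec-1-en-3-ol
Product: 18 (3R,4S,6S,8S,9R)-4-bromo-8-chloro-1-(hydroxymethyl)-5,5,9-trimethylspiro[5.5]undec-1-ene-3,9-diol
Conditions: HF·pyridine, pyridine, THF, 0 → 23 °C
Reagents that add atoms: none
Why: Fluoride-mediated cleavage of both silyl ethers under buffered, non-basic conditions, which avoids alkoxide formation next to either halogen (no semipinacol shift) and acid ionisation of the allylic alcohols.

Step 12
Reactants: 18 (3R,4S,6S,8S,9R)-4-bromo-8-chloro-1-(hydroxymethyl)-5,5,9-trimethylspiro[5.5]undec-1-ene-3,9-diol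
Product: 21 (2S,3R,6S,8S,9R)-2-bromo-8-chloro-1,1,9-trimethyl-5-methylidenespiro[5.5]undecane-3,9-diol, via allyl sulfonylhydrazine 19 (not isolated), via allyl diazene 20 (not isolated)
Conditions: 2-nitrobenzenesulfonohydrazide (1.5 equiv), PPh3 (1.5 equiv), diethyl azodicarboxylate (1.5 equiv), THF, −30 °C; then 23 °C
Reagents that add atoms: 2-nitrobenzenesulfonohydrazide, NNS(=O)(=O)c1ccccc1[N+](=O)[O-] (nitrogen and sulfur only in 19 and 20)
Why: Myers reductive 1,3-transposition of an allylic alcohol: Mitsunobu displacement at the primary allylic carbon, much faster than at the hindered secondary or tertiary hydroxyl, gives 19, which loses sulfinate on warming. The monoalkyl diazene 20 extrudes N2 in a retro-ene shift that delivers hydrogen to the ring carbon and moves the double bond to the exocyclic position; no stereocentre is touched and the neutral conditions leave both cis halohydrins intact.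

## Compound list

1 | anisole (methoxybenzene) | COc1ccccc1 | starting material
2 | 3-methylbut-2-enoic acid | CC(C)=CC(O)=O | starting material
3 | 3-(4-methoxyphenyl)-3-methylbutanoic acid | COc1ccc(cc1)C(C)(C)CC(O)=O | intermediate
4 | 3-(4-hydroxyphenyl)-3-methylbutanoic acid | OC(=O)CC(C)(C)c1ccc(O)cc1 | intermediate
5 | 3-(4-hydroxyphenyl)-N-methoxy-N,3-dimethylbutanamide | CON(C)C(=O)CC(C)(C)c1ccc(O)cc1 | intermediate
6 | tert-butyl(dimethyl)(prop-2-yn-1-yloxy)silane | C#CCO[Si](C)(C)C(C)(C)C | starting material
7 | lithium 3-{[tert-butyl(dimethyl)silyl]oxy}prop-1-yn-1-ide | [Li+].[C-]#CCO[Si](C)(C)C(C)(C)C | intermediate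
8 | 1-{[tert-butyl(dimethyl)silyl]oxy}-6-(4-hydroxyphenyl)-6-methylhept-2-yn-4-one | CC(C)(C)[Si](C)(C)OCC#CC(=O)CC(C)(C)c1ccc(O)cc1 | intermediate
9 | 1-({[tert-butyl(dimethyl)silyl]oxy}methyl)-5,5-dimethylspiro[5.5]undeca-1,7,10-triene-3,9-dione (achiral) | CC(C)(C)[Si](C)(C)OCC1=CC(=O)CC(C)(C)C12C=CC(=O)C=C2 | intermediate
10 | (6R)-1-({[tert-butyl(dimethyl)silyl]oxy}methyl)-9-{[diethoxy(methyl)silyl]oxy}-5,5-dimethylspiro[5.5]undeca-1,7,9-trien-3-one | CC(C)(C)[Si](C)(C)OCC1=CC(=O)CC(C)(C)[C@]12CC=C(O[Si](C)(OCC)OCC)C=C2 | intermediate
11 | (6R)-1-({[tert-butyl(dimethyl)silyl]oxy}methyl)-5,5-dimethylspiro[5.5]undeca-1,7-diene-3,9-dione | CC(C)(C)[Si](C)(C)OCC1=CC(=O)CC(C)(C)[C@]12CCC(=O)C=C2 | intermediate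
12 | (6R)-1-({[tert-butyl(dimethyl)silyl]oxy}methyl)-9-{[dimethyl(phenyl)silyl]oxy}-5,5-dimethylspiro[5.5]undeca-1,8-dien-3-one | CC(C)(C)[Si](C)(C)OCC1=CC(=O)CC(C)(C)[C@]12CCC(O[Si](C)(C)c3ccccc3)=CC2 | intermediate
13 | (6R,8S)-1-({[tert-butyl(dimethyl)silyl]oxy}methyl)-8-chloro-5,5-dimethylspiro[5.5]undec-1-ene-3,9-dione | CC(C)(C)[Si](C)(C)OCC1=CC(=O)CC(C)(C)[C@]12CCC(=O)[C@@H](Cl)C2 | intermediate
14 | (6R,8S,9R)-1-({[tert-butyl(dimethyl)silyl]oxy}methyl)-8-chloro-9-hydroxy-5,5,9-trimethylspiro[5.5]undec-1-en-3-one | CC(C)(C)[Si](C)(C)OCC1=CC(=O)CC(C)(C)[C@]12CC[C@@](C)(O)[C@@H](Cl)C2 | intermediate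
15 | tert-butyl{[(6R,8S,9R)-8-chloro-5,5,9-trimethyl-3,9-bis(trimethylsilyloxy)spiro[5.5]undeca-1,3-dien-1-yl]methoxy}dimethylsilane | CC(C)(C)[Si](C)(C)OCC1=CC(O[Si](C)(C)C)=CC(C)(C)[C@]12CC[C@@](C)(O[Si](C)(C)C)[C@@H](Cl)C2 | intermediate
16 | (6S,8S,9R)-4-bromo-1-({[tert-butyl(dimethyl)silyl]oxy}methyl)-8-chloro-5,5,9-trimethyl-9-[(trimethylsilyl)oxy]spiro[5.5]undec-1-en-3-one, both C4 epimers | CC(C)(C)[Si](C)(C)OCC1=CC(=O)C(Br)C(C)(C)[C@]12CC[C@@](C)(O[Si](C)(C)C)[C@@H](Cl)C2 | intermediate
17 | (3R,4S,6S,8S,9R)-4-bromo-1-({[tert-butyl(dimethyl)silyl]oxy}methyl)-8-chloro-5,5,9-trimethyl-9-[(trimethylsilyl)oxy]spiro[5.5]undec-1-en-3-ol | CC(C)(C)[Si](C)(C)OCC1=C[C@@H](O)[C@@H](Br)C(C)(C)[C@]12CC[C@@](C)(O[Si](C)(C)C)[C@@H](Cl)C2 | intermediate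
18 | (3R,4S,6S,8S,9R)-4-bromo-8-chloro-1-(hydroxymethyl)-5,5,9-trimethylspiro[5.5]undec-1-ene-3,9-diol | OCC1=C[C@@H](O)[C@@H](Br)C(C)(C)[C@]12CC[C@@](C)(O)[C@@H](Cl)C2 | intermediate
19 | N-{[(3R,4S,6S,8S,9R)-4-bromo-8-chloro-3,9-dihydroxy-5,5,9-trimethylspiro[5.5]undec-1-en-1-yl]methyl}-2-nitrobenzenesulfonohydrazide (alkyl group on the sulfonylated nitrogen) | NN(CC1=C[C@@H](O)[C@@H](Br)C(C)(C)[C@]12CC[C@@](C)(O)[C@@H](Cl)C2)S(=O)(=O)c1ccccc1[N+](=O)[O-] | intermediate
20 | {[(3R,4S,6S,8S,9R)-4-bromo-8-chloro-3,9-dihydroxy-5,5,9-trimethylspiro[5.5]undec-1-en-1-yl]methyl}diazene | N=NCC1=C[C@@H](O)[C@@H](Br)C(C)(C)[C@]12CC[C@@](C)(O)[C@@H](Cl)C2 | intermediate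
21 | (2S,3R,6S,8S,9R)-2-bromo-8-chloro-1,1,9-trimethyl-5-methylidenespiro[5.5]undecane-3,9-diol | C=C1C[C@@H](O)[C@@H](Br)C(C)(C)[C@]12CC[C@@](C)(O)[C@@H](Cl)C2 | target

## Step count and least certain steps

Total: 12 steps. Longest linear sequence: 12 steps (1 and 2 to 21); 6 enters in step 4 as purchased.

Step 5 (key step). What may go wrong: the closure joins two fully substituted carbons and may be slow, so that intermolecular O–H addition of the phenol to the activated ynone, attack at the α-alkyne carbon or loss of the silyl ether take over. The fallback replaces catalytic π-acid activation by a stoichiometric iodonium on the methyl ether; it sets out from 3 and returns at 9. 3 is coupled with MeNHOMe·HCl as in step 3 to N-methoxy-3-(4-methoxyphenyl)-N,3-dimethylbutanamide F1, which reacts with 7 to give the anisole ynone 1-{[tert-butyl(dimethyl)silyl]oxy}-6-(4-methoxyphenyl)-6-methylhept-2-yn-4-one F2. ICl in CH2Cl2 at −78 °C then brings about electrophilic ipso-iodocyclisation, chloride removing the O-methyl group from the oxocarbenium ion, to give 1-({[tert-butyl(dimethyl)silyl]oxy}methyl)-2-iodo-5,5-dimethylspiro[5.5]undeca-1,7,10-triene-3,9-dione F3. The vinyl iodide is hydrogenolysed with Pd(OAc)2, PPh3 and HCO2H/Et3N in DMF to 9.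

Step 6. What may go wrong: poor discrimination of the two arms, because the catalyst must tell a quaternary sp3 carbon from a fully substituted sp2 carbon on C6, and partial reduction of the ring A enone. The fallback is biocatalytic; it sets out from 9 and returns at 11. One dienone C=C is reduced by an ene-reductase of the Old Yellow Enzyme family with NADPH recycled by glucose and glucose dehydrogenase, a known way to desymmetrise 4,4-disubstituted cyclohexa-2,5-dienones in which flavin hydride transfer, not a metal hydride, selects the arm. It makes no new compound.

Step 7. What may go wrong: hydrolysis of the enol silane before chlorination, which erases the C6 information; sluggish or double chlorination of a hindered enol silane; an unfavourable epimer ratio at C8. The fallback puts chlorine on the enone first and adds hydride second; it sets out from 11 and returns at 13. α-Chlorination of the ring B enone with PhICl2 and pyridine (chlorine addition, loss of HCl) gives the 2-chloro enone (6R)-1-({[tert-butyl(dimethyl)silyl]oxy}methyl)-8-chloro-5,5-dimethylspiro[5.5]undeca-1,7-diene-3,9-dione F4, in which the position of chlorine no longer depends on an enol silane. Copper hydride conjugate reduction ([(Ph3P)CuH]6, PhMe2SiH), aqueous acid and the LiCl equilibration then give 13.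

Step 8. What may go wrong: poor facial selectivity (axial entry of methyl gives the trans chlorohydrin), enolisation of the α-chloro ketone, or attack at the ring A carbonyl. In the fallback oxygen, not carbon, enters at C9; it sets out from 13 and returns at 14. Methylenation of the ring B ketone with Cp2Ti(μ-CH2)(μ-Cl)AlMe2 (Tebbe reagent) at −40 °C gives (6R,8S)-1-({[tert-butyl(dimethyl)silyl]oxy}methyl)-8-chloro-5,5-dimethyl-9-methylidenespiro[5.5]undec-1-en-3-one F5. Oxymercuration with Hg(OAc)2 in THF/H2O gives the Markovnikov adduct {[(6R,8S,9R)-1-({[tert-butyl(dimethyl)silyl]oxy}methyl)-8-chloro-9-hydroxy-5,5-dimethyl-3-oxospiro[5.5]undec-1-en-9-yl]methyl}mercury acetate F6, and brief treatment with NaBH4/NaOH at 0 °C replaces mercury by hydrogen to give 14. Because the nucleophile that attacks C9 is now water, a facial preference that put methyl on the wrong side is expected to put hydroxyl on the right one.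

Step 10. What may go wrong: epimerisation at C4 slower than reduction (the resolution is then only kinetic), a catalyst preference too weak for a ketone flanked by a vinyl and a bulky bromo-alkyl group, or competing 1,4-reduction. The fallback is a substrate-controlled reduction with recycling; it sets out from 16 and returns at 17. i-Bu2AlH in CH2Cl2 at −78 °C should reduce both C4 epimers from the equatorial side and give the two cis bromohydrins, 17 and its diastereomer (3S,4R,6S,8S,9R)-4-bromo-1-({[tert-butyl(dimethyl)silyl]oxy}methyl)-8-chloro-5,5,9-trimethyl-9-[(trimethylsilyl)oxy]spiro[5.5]undec-1-en-3-ol F7. They are separated by chromatography, and F7 is oxidised with Dess–Martin periodinane back to 16, whose C4 is re-equilibrated with Et3N before the next pass.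

## Further compounds

F1 | step 5 | N-methoxy-3-(4-methoxyphenyl)-N,3-dimethylbutanamide | COc1ccc(cc1)C(C)(C)CC(=O)N(C)OC
F2 | step 5 | 1-{[tert-butyl(dimethyl)silyl]oxy}-6-(4-methoxyphenyl)-6-methylhept-2-yn-4-one | COc1ccc(cc1)C(C)(C)CC(=O)C#CCO[Si](C)(C)C(C)(C)C
F3 | step 5 | 1-({[tert-butyl(dimethyl)silyl]oxy}methyl)-2-iodo-5,5-dimethylspiro[5.5]undeca-1,7,10-triene-3,9-dione | CC(C)(C)[Si](C)(C)OCC1=C(I)C(=O)CC(C)(C)C12C=CC(=O)C=C2
F0 | step 6 | none | none
F4 | step 7 | (6R)-1-({[tert-butyl(dimethyl)silyl]oxy}methyl)-8-chloro-5,5-dimethylspiro[5.5]undeca-1,7-diene-3,9-dione | CC(C)(C)[Si](C)(C)OCC1=CC(=O)CC(C)(C)[C@]12CCC(=O)C(Cl)=C2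
F5 | step 8 | (6R,8S)-1-({[tert-butyl(dimethyl)silyl]oxy}methyl)-8-chloro-5,5-dimethyl-9-methylidenespiro[5.5]undec-1-en-3-one | CC(C)(C)[Si](C)(C)OCC1=CC(=O)CC(C)(C)[C@]12CCC(=C)[C@@H](Cl)C2
F6 | step 8 | {[(6R,8S,9R)-1-({[tert-butyl(dimethyl)silyl]oxy}methyl)-8-chloro-9-hydroxy-5,5-dimethyl-3-oxospiro[5.5]undec-1-en-9-yl]methyl}mercury acetate | CC(C)(C)[Si](C)(C)OCC1=CC(=O)CC(C)(C)[C@]12CC[C@@](C[Hg]OC(C)=O)(O)[C@@H](Cl)C2
F7 | step 10 | (3S,4R,6S,8S,9R)-4-bromo-1-({[tert-butyl(dimethyl)silyl]oxy}methyl)-8-chloro-5,5,9-trimethyl-9-[(trimethylsilyl)oxy]spiro[5.5]undec-1-en-3-ol | CC(C)(C)[Si](C)(C)OCC1=C[C@H](O)[C@H](Br)C(C)(C)[C@]12CC[C@@](C)(O[Si](C)(C)C)[C@@H](Cl)C2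
A1 | alternative 1 | (2S,3R,6S,8S,9R)-2-bromo-8-chloro-1,1,9-trimethyl-5-methylidene-9-[(triethylsilyl)oxy]spiro[5.5]undecan-3-ol (triethylsilyl ether of 21) | C=C1C[C@@H](O)[C@@H](Br)C(C)(C)[C@]12CC[C@@](C)(O[Si](CC)(CC)CC)[C@@H](Cl)C2
A2 | alternative 1 | 2-bromo-3-[3-chloro-4-methyl-1-(prop-1-en-2-yl)-4-(triethylsilyloxy)cyclohexyl]-3-methylbutanal, configured as in A1 | O=C[C@@H](Br)C(C)(C)[C@@]1(C(C)=C)CC[C@@](C)(O[Si](CC)(CC)CC)[C@@H](Cl)C1
A3 | alternative 2 | 8-chloro-5,5-dimethyl-3-(2-methylpropoxy)spiro[5.5]undeca-2,7,10-triene-1,9-dione, spiro centre as in the SMILES | CC(C)COC1=CC(=O)[C@@]2(C=CC(=O)C(Cl)=C2)C(C)(C)C1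
A4 | alternative 2 | 10,10-dimethyl-8-(2-methylpropoxy)-2-[(trimethylsilyl)oxy]spiro[4.5]deca-1,3,7-trien-6-one, spiro centre as in A3 | CC(C)COC1=CC(=O)[C@@]2(C=CC(O[Si](C)(C)C)=C2)C(C)(C)C1
A5 | alternative 3 | spiro α-quaternary ketone: ring A with C5 ketone, C3 tert-butyldimethylsilyl ether and C2 bromide (locants of 21), ring B with C9 as ethylene ketal, configured as in the SMILES | O=C1C[C@@H](O[Si](C)(C)C(C)(C)C)[C@@H](Br)C(C)(C)C12CCC3(CC2)OCCO3
A6 | alternative 3 | 3-bromo-4-[tert-butyl(dimethyl)silyl]oxy-6-(1,4-dioxaspiro[4.5]decan-8-ylidene)-2-methyl-6-[(trimethylsilyl)oxy]hexan-2-yl trifluoroacetate, configured as in A5 | CC(C)(OC(=O)C(F)(F)F)[C@H](Br)[C@H](O[Si](C)(C)C(C)(C)C)CC(O[Si](C)(C)C)=C1CCC2(CC1)OCCO2
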